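- Multiply each flask's catalyst charge c by its time t. This product, D = ct, is the catalyst dose, and the bullets below test it as the clock of the flask. The peak dose D* = 683 mM·min is taken midway between beta's two highest target readings, at 15.0 min and 20.0 min, and it carries the scatter of those readings.

in all of them: substrate 2.2 M; partner 2.64 M
- delta: free catalyst 9.6 mM; run made earlier
- beta: free catalyst 39 mM; run made earlier
- maple: free catalyst 8.0 mM; time 50 min
- larch: free catalyst 12 mM; time 50 min
- cedar: free catalyst 20 mM; time 50 min
- elm: free catalyst 25 mM; time 50 min

| run | time / min | target / % | substrate / % |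
|---|---|---|---|
| delta | 3.00 | 3.1 | 97.2 |
| delta | 5.00 | 3.6 | 94.5 |
| delta | 10.0 | 7.4 | 92.0 |
| delta | 20.0 | 12.1 | 84.4 |
| delta | 40.0 | 16.4 | 72.3 |
| beta | 8.00 | 14.5 | 77.0 |
| beta | 15.0 | 17.4 | 61.8 |
| beta | 20.0 | 17.9 | 53.6 |
| beta | 30.0 | 15.5 | 41.1 |
| beta | 40.0 | 13.5 | 31.5 |

(scatter of a reading: 0.5 percentage points)

- on the list of suspects stand: partner + free catalyst <-> catalyst intermediate A; catalyst intermediate A <-> catalyst intermediate B; substrate + catalyst intermediate B <-> catalyst intermediate C; catalyst intermediate C <-> free catalyst + target; free catalyst + target -> free catalyst + over-reaction product; 2 free catalyst <-> resting dimer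
- "hardly changes" means that all values lie within two and a half points (for a concentration: within two and a half percent of the largest)

- amount of target at the end, in percent of the substrate charged for maple, larch, cedar, elm, in this order
- the course of these numbers from the first flask to the last (falls, then rises / rises, then falls / rises all the way / falls all the way / hardly changes)

- The test of the clock comes first. Delta's last dose, 384 mM·min, lies between beta's first two, and its substrate reading, 72.3%, lies between theirs, 77.0% and 61.8%.
- Fastest rung: delta already shows 3.1% target at 3.00 min, so you see no start-up lag in the readings.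
- Middle rung: at its peak, target is made as fast as it is consumed. The ratio of the two rate constants, the selectivity factor s, is therefore substrate over target there. Beta's peak lies near its two highest target readings, where substrate over target reads 3.55 and 2.99, so I take their mean, s = 3.27, as a reading for beta.
- Slowest rung: beta's substrate lifetime, from its last reading, is τ = 34.6 min, while its target lifetime is τ/s = 10.6 min, which is shorter. Past the peak, target therefore trails the slowly falling substrate, and the top of the curve stays flat.
- My own reckoning reads the asked flasks off the dose curve. Maple's 400 mM·min gives about 16.4%, larch's 600 mM·min about 17.4%, cedar's lies between the larch and elm values, and elm's 1250 mM·min gives 15.1%. That spread of 2.3 percentage points lies just inside the margin, so I say the course hardly changes, though narrowly.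
- The forecast differs on the course. It holds that “the peak simply arrives earlier with more catalyst” and gives 16.8%, 17.9%, 16.5% and 14.7%, with the course rises, then falls.
- The simulation gives 16.7%, 17.9%, 16.9% and 15.5%, so the course is hardly changes.

    partner + free catalyst ⇌ catalyst intermediate A (K = 0.900 M⁻¹, k = 0.120 M⁻¹ s⁻¹)
    catalyst intermediate A ⇌ catalyst intermediate B (K = 96.0, k = 30.0 s⁻¹)
    substrate + catalyst intermediate B ⇌ catalyst intermediate C (K = 0.0790 M⁻¹, k = 0.120 M⁻¹ s⁻¹)
    catalyst intermediate C ⇌ free catalyst + target (K = 1.20 M, k = 0.350 s⁻¹)
    free catalyst + target → free catalyst + over-reaction product (k = 0.480 M⁻¹ s⁻¹)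
    2 free catalyst ⇌ resting dimer (K = 47.0 M⁻¹, k = 0.150 M⁻¹ s⁻¹)

- Hold the peak time t* = D*/c against the run time. For elm, t* is 27.3 min, earlier than the end at 50 min, and elm's target goes from 17.9% at 25.0 min down to 15.5% at 50.0 min. For larch, t* is 56.9 min, later than that end, and larch's target climbs from 15.1% at 25.0 min to 17.9% at 50.0 min.

Readings and results were generated by integration from invented constants; the scatter is artificial.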